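The target, numbered as a cycloundec-1-ene-1-carboxylic acid, holds a 1,5-diene: exocyclic methylidene C12=C5, ring carbons C4–C3, ring enoate C2=C1. Its retro-[3,3] shift contracts the eleven-membered ring to a cyclononane in which C12 is a ring CH2 and C1 a quaternary carbon carrying vinyl and ester. Forward, one thermal Cope rearrangement breaks C1–C12, forms C3–C4, enlarges the ring by two carbons, unveils the methylidene, sets the (E)-enoate and erases the uncontrolled quaternary centre, so both C1 epimers converge. The cyclononane comes from two α-alkylations of a crotonate dienolate and a Nozaki–Hiyama–Kishi closure that also installs the C6 carbinol.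

Key step: step 11

Remark: carbons keep the target's locants in the text (C1 carries the carboxyl, C5 the methylidene carbon C12, C6 the hydroxyl, C8 the two methyls, C10 the angelate); 13 and 15–18 are carried as both epimers at C1, and systematic names use their own locants.

Step 1
Reactants: 1 crotonic acid; 2 2-(trimethylsilyl)ethanol
Product: 3 2-(trimethylsilyl)ethyl (E)-but-2-enoate
Conditions: DCC, DMAP (5 mol%), CH2Cl2, 0 °C to rt
Reagents that add atoms: none
Why: Steglich esterification; the 2-(trimethylsilyl)ethyl (TMSE) ester should survive amide bases, Cr(II), 180 °C and mild acid and is cleaved at the end by fluoride.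

Step 2
Reactants: 4 methyl 3,3-dimethylpent-4-enoate
Product: 5 N-methoxy-N,3,3-trimethylpent-4-enamide
Conditions: MeNH(OMe)·HCl, i-PrMgCl, THF, −20 to 0 °C
Reagents that add atoms: N,O-dimethylhydroxylamine hydrochloride, CNOC.Cl
Why: Weinreb amide formation by aminolysis of the ester with the magnesium amide; the amide is a latent C6 aldehyde that resists enolates and does not lactonise with the later C10 hydroxyl.

Step 3
Reactants: 5 N-methoxy-N,3,3-trimethylpent-4-enamide
Product: 6 N-methoxy-N,3,3-trimethyl-6-oxohexanamide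
Conditions: Rh(acac)(CO)2 (1 mol%), Xantphos, CO/H2 (1:1, 10 bar), toluene, 80 °C
Reagents that add atoms: carbon monoxide, [C-]#[O+]
Why: Rh-catalysed hydroformylation; the quaternary allylic carbon and the wide-bite-angle ligand should allow only the linear aldehyde.

Step 4
Reactants: 6 N-methoxy-N,3,3-trimethyl-6-oxohexanamide
Product: 9 (5S)-5,6-dihydroxy-N-methoxy-N,3,3-trimethylhexanamide, via anilinooxy aldehyde 7 (not isolated), via anilinooxy alcohol 8 (not isolated)
Conditions: D-proline (20 mol%), PhNO, MeCN, −20 °C; NaBH4, MeOH, 0 °C; then H2 (1 atm), Pd/C, rt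
Reagents that add atoms: nitrosobenzene, O=Nc1ccccc1
Why: Proline-catalysed α-aminoxylation (enamine catalysis) sets C10: the carboxylic acid of D-proline steers the oxygen of PhNO to the enamine face that gives the (S)-C–O centre (L-proline gives R), borohydride removes the epimerisable aldehyde and hydrogenolysis cleaves the weak O–N bond.

Step 5
Reactants: 9 (5S)-5,6-dihydroxy-N-methoxy-N,3,3-trimethylhexanamide
Product: 11 (2S)-6-[methoxy(methyl)amino]-4,4-dimethyl-6-oxo-2-(triethylsilyloxy)hexyl trifluoromethanesulfonate, via hydroxy triflate 10 (not isolated)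
Conditions: Tf2O (1.05 equiv), 2,6-lutidine, CH2Cl2, −78 °C; then TESOTf, −78 °C; cold silica plug, used at once
Reagents that add atoms: trifluoromethanesulfonic anhydride, O=S(=O)(OS(=O)(=O)C(F)(F)F)C(F)(F)F; triethylsilyl trifluoromethanesulfonate, CC[Si](CC)(CC)OS(=O)(=O)C(F)(F)F
Why: One-pot selective sulfonylation and silylation of a 1,2-diol: the primary hydroxyl should be triflated first at −78 °C and the secondary one capped as the TES ether before it can close to the epoxide.

Step 6
Reactants: 3 2-(trimethylsilyl)ethyl (E)-but-2-enoate; 11 (2S)-6-[methoxy(methyl)amino]-4,4-dimethyl-6-oxo-2-(triethylsilyloxy)hexyl trifluoromethanesulfonate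
Product: 13 2-(trimethylsilyl)ethyl (4R)-2-ethenyl-8-[methoxy(methyl)amino]-6,6-dimethyl-8-oxo-4-(triethylsilyloxy)octanoate (both epimers at the ester α-carbon), via lithium dienolate 12 (not isolated)
Conditions: 3 (1.3 equiv), LDA, HMPA, THF, −78 °C; then 11, −78 to −50 °C
Reagents that add atoms: none
Why: Deconjugative α-alkylation of a crotonate dienolate (γ-deprotonation by LDA·HMPA, kinetic attack at C-α) by SN2 on the primary triflate forms C1–C11; the new C1 stereocentre forms without control and is re-enolised in step 7 (the descriptor at the silyloxy carbon changes from S to R by CIP priority only).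

Step 7
Reactants: 13 2-(trimethylsilyl)ethyl (4R)-2-ethenyl-8-[methoxy(methyl)amino]-6,6-dimethyl-8-oxo-4-(triethylsilyloxy)octanoate
Product: 15 2-(trimethylsilyl)ethyl (4S)-2-(2-bromoprop-2-en-1-yl)-2-ethenyl-8-[methoxy(methyl)amino]-6,6-dimethyl-8-oxo-4-(triethylsilyloxy)octanoate (both epimers at the quaternary carbon), via lithium dienolate 14 (not isolated)
Conditions: LDA (1.1 equiv), HMPA, THF, −78 °C; then 2,3-dibromopropene, −78 to −30 °C
Reagents that add atoms: 2,3-dibromoprop-1-ene, BrCC(Br)=C
Why: Enolate alkylation: the doubly activated allylic α-C–H is the most acidic site, the lithium dienolate should react at C-α with the allylic bromide (the vinylic bromide is inert) and give the quaternary C1 as both epimers, which is acceptable because this centre becomes sp2 in step 11.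

Step 8
Reactants: 15 2-(trimethylsilyl)ethyl (4S)-2-(2-bromoprop-2-en-1-yl)-2-ethenyl-8-[methoxy(methyl)amino]-6,6-dimethyl-8-oxo-4-(triethylsilyloxy)octanoate
Product: 16 2-(trimethylsilyl)ethyl (4S)-2-(2-bromoprop-2-en-1-yl)-2-ethenyl-6,6-dimethyl-8-oxo-4-(triethylsilyloxy)octanoate (both epimers at the quaternary carbon)
Conditions: DIBAL-H (1.3 equiv), THF, −78 °C; Rochelle salt
Reagents that add atoms: none
Why: Weinreb amide reduction: the N,O-chelated aluminium hemiaminal releases the aldehyde only on work-up, and the ester on the quaternary carbon should be too hindered to compete at −78 °C.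

Step 9
Reactants: 16 2-(trimethylsilyl)ethyl (4S)-2-(2-bromoprop-2-en-1-yl)-2-ethenyl-6,6-dimethyl-8-oxo-4-(triethylsilyloxy)octanoate
Product: 17 2-(trimethylsilyl)ethyl (4S,8S)-1-ethenyl-4-hydroxy-6,6-dimethyl-3-methylidene-8-(triethylsilyloxy)cyclononane-1-carboxylate (both epimers at the ester-bearing ring carbon)
Conditions: CrCl2, chiral oxazoline–sulfonamide ligand (antipode that directs Re-face addition), Et3N, NiCl2·(2,9-dimethylphenanthroline) (10 mol%), MeCN/THF, rt, slow addition to 2 mM
Reagents that add atoms: none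
Why: Intramolecular Nozaki–Hiyama–Kishi reaction: Ni inserts into the C–Br bond, the alkenylchromium(III) adds only to the aldehyde and closes the nine-membered ring through C5–C6 (helped by the gem-dimethyl group and the quaternary C1), and the chromium-bound chiral sulfonamide should deliver the alkenyl group to the Re face of the aldehyde, which gives the (S)-carbinol at C6.

Step 10
Reactants: 17 2-(trimethylsilyl)ethyl (4S,8S)-1-ethenyl-4-hydroxy-6,6-dimethyl-3-methylidene-8-(triethylsilyloxy)cyclononane-1-carboxylate
Product: 18 2-(trimethylsilyl)ethyl (4S,8S)-4-[tert-butyl(dimethyl)silyl]oxy-1-ethenyl-6,6-dimethyl-3-methylidene-8-(triethylsilyloxy)cyclononane-1-carboxylate (both epimers at the ester-bearing ring carbon)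
Conditions: TBSOTf, 2,6-lutidine, CH2Cl2, −78 to 0 °C
Reagents that add atoms: tert-butyldimethylsilyl trifluoromethanesulfonate, CC(C)(C)[Si](C)(C)OS(=O)(=O)C(F)(F)F
Why: Silyl ether formation with a silyl triflate masks the hindered allylic C6 hydroxyl so that only the C10 oxygen is acylated later, and TBS should outlast the removal of TES.

Step 11
Reactants: 18 2-(trimethylsilyl)ethyl (4S,8S)-4-[tert-butyl(dimethyl)silyl]oxy-1-ethenyl-6,6-dimethyl-3-methylidene-8-(triethylsilyloxy)cyclononane-1-carboxylate
Product: 19 2-(trimethylsilyl)ethyl (1E,6S,10S)-6-[tert-butyl(dimethyl)silyl]oxy-8,8-dimethyl-5-methylidene-10-(triethylsilyloxy)cycloundec-1-ene-1-carboxylate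
Conditions: toluene (degassed, 5 mM), BHT (cat.), sealed tube, 180 °C
Reagents that add atoms: none
Why: Thermal Cope rearrangement: the 1,5-diene C4=C5–C12–C1–C2=C3 of 18 reorganises through a six-membered chair-like array, the ring bond C1–C12 breaks while C3–C4 forms, so the nine-membered ring grows by two carbons, C12 becomes the exocyclic methylidene and C1 the α-carbon of a conjugated ester. The closest known reaction types are the Cope rearrangement of 3-alkoxycarbonyl-1,5-dienes, which is driven by conjugation, and the Claisen ring expansion of 2-methylene-6-vinyl oxacycles, of which this is the all-carbon counterpart. The eleven-membered ring is not closed end to end but arises by ring expansion, so no exo or endo closure mode applies; the driving force is the new trisubstituted enoate and the loss of the congested quaternary centre. No new stereocentre forms and C6 and C10 are not touched; the quaternary C1 is destroyed, so both C1 epimers of 18 should converge on one product. The step needs the (1E) geometry: the six-carbon tether C11–C10–C9–C8–C7–C6 can bridge C1 and C5 of the pericyclic array only when the C1–C11 bond is pseudo-axial, that is syn to C3, which leaves the ester pseudo-equatorial, trans to C3 and free to conjugate. Only one 1,5-diene is present, so there is no regiochemical alternative.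

Step 12
Reactants: 19 2-(trimethylsilyl)ethyl (1E,6S,10S)-6-[tert-butyl(dimethyl)silyl]oxy-8,8-dimethyl-5-methylidene-10-(triethylsilyloxy)cycloundec-1-ene-1-carboxylate
Product: 20 2-(trimethylsilyl)ethyl (1E,6S,10S)-6-[tert-butyl(dimethyl)silyl]oxy-10-hydroxy-8,8-dimethyl-5-methylidenecycloundec-1-ene-1-carboxylate
Conditions: PPTS (0.2 equiv), MeOH/CH2Cl2, 0 °C
Reagents that add atoms: none
Why: Acid-catalysed methanolysis of silyl ethers should be far faster for the secondary TES ether than for the secondary allylic TBS ether, and the TMSE ester is inert.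

Step 13
Reactants: 20 2-(trimethylsilyl)ethyl (1E,6S,10S)-6-[tert-butyl(dimethyl)silyl]oxy-10-hydroxy-8,8-dimethyl-5-methylidenecycloundec-1-ene-1-carboxylate
Product: 21 2-(trimethylsilyl)ethyl (1E,6S,10S)-6-[tert-butyl(dimethyl)silyl]oxy-8,8-dimethyl-5-methylidene-10-{[(2Z)-2-methylbut-2-enoyl]oxy}cycloundec-1-ene-1-carboxylate
Conditions: angelic acid, 2,4,6-trichlorobenzoyl chloride, Et3N, toluene, rt; then 20, 75 °C (no DMAP)
Reagents that add atoms: angelic acid [(2Z)-2-methylbut-2-enoic acid], C/C=C(/C)C(=O)O
Why: Yamaguchi esterification through the mixed anhydride, run without DMAP, should acylate the hindered secondary alcohol with angelic acid without isomerising the Z double bond to the tiglate.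

Step 14
Reactants: 21 2-(trimethylsilyl)ethyl (1E,6S,10S)-6-[tert-butyl(dimethyl)silyl]oxy-8,8-dimethyl-5-methylidene-10-{[(2Z)-2-methylbut-2-enoyl]oxy}cycloundec-1-ene-1-carboxylate
Product: 22 (1E,6S,10S)-6-hydroxy-8,8-dimethyl-5-methylidene-10-{[(2Z)-2-methylbut-2-enoyl]oxy}cycloundec-1-ene-1-carboxylic acid (target)
Conditions: TASF, DMF, 0 °C to rt; aq. NH4Cl
Reagents that add atoms: none
Why: Fluoride-induced fragmentation of the 2-(trimethylsilyl)ethyl ester (loss of Me3SiF and ethene) and desilylation of the TBS ether in one operation, under near-neutral conditions that should spare the angelate and the γ-acyloxy enoate.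

Compound list
1 | crotonic acid [(E)-but-2-enoic acid] | C/C=C/C(=O)O | starting material
2 | 2-(trimethylsilyl)ethanol | C[Si](C)(C)CCO | starting material
3 | 2-(trimethylsilyl)ethyl (E)-but-2-enoate | C/C=C/C(=O)OCC[Si](C)(C)C | intermediate
4 | methyl 3,3-dimethylpent-4-enoate | C=CC(C)(C)CC(=O)OC | starting material
5 | N-methoxy-N,3,3-trimethylpent-4-enamide | C=CC(C)(C)CC(=O)N(C)OC | intermediate
6 | N-methoxy-N,3,3-trimethyl-6-oxohexanamide | O=CCCC(C)(C)CC(=O)N(C)OC | intermediate
7 | (5S)-N-methoxy-N,3,3-trimethyl-6-oxo-5-(phenylaminooxy)hexanamide | O=C[C@@H](ONc1ccccc1)CC(C)(C)CC(=O)N(C)OC | intermediate (not isolated)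
8 | (5S)-6-hydroxy-N-methoxy-N,3,3-trimethyl-5-(phenylaminooxy)hexanamide | OC[C@@H](ONc1ccccc1)CC(C)(C)CC(=O)N(C)OC | intermediate (not isolated)
9 | (5S)-5,6-dihydroxy-N-methoxy-N,3,3-trimethylhexanamide | OC[C@@H](O)CC(C)(C)CC(=O)N(C)OC | intermediate
10 | (2S)-2-hydroxy-6-[methoxy(methyl)amino]-4,4-dimethyl-6-oxohexyl trifluoromethanesulfonate | O=S(=O)(OC[C@@H](O)CC(C)(C)CC(=O)N(C)OC)C(F)(F)F | intermediate (not isolated)
11 | (2S)-6-[methoxy(methyl)amino]-4,4-dimethyl-6-oxo-2-(triethylsilyloxy)hexyl trifluoromethanesulfonate | O=S(=O)(OC[C@@H](O[Si](CC)(CC)CC)CC(C)(C)CC(=O)N(C)OC)C(F)(F)F | intermediate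
12 | lithium dienolate of 3 | [Li]OC(=CC=C)OCC[Si](C)(C)C | intermediate (not isolated)
13 | 2-(trimethylsilyl)ethyl (4R)-2-ethenyl-8-[methoxy(methyl)amino]-6,6-dimethyl-8-oxo-4-(triethylsilyloxy)octanoate, both epimers at the ester α-carbon | C=CC(C(=O)OCC[Si](C)(C)C)C[C@@H](O[Si](CC)(CC)CC)CC(C)(C)CC(=O)N(C)OC | intermediate
14 | lithium dienolate of 13 | C=CC(=C(O[Li])OCC[Si](C)(C)C)C[C@@H](O[Si](CC)(CC)CC)CC(C)(C)CC(=O)N(C)OC | intermediate (not isolated)
15 | 2-(trimethylsilyl)ethyl (4S)-2-(2-bromoprop-2-en-1-yl)-2-ethenyl-8-[methoxy(methyl)amino]-6,6-dimethyl-8-oxo-4-(triethylsilyloxy)octanoate, both epimers at the quaternary carbon | C=CC(CC(Br)=C)(C(=O)OCC[Si](C)(C)C)C[C@@H](O[Si](CC)(CC)CC)CC(C)(C)CC(=O)N(C)OC | intermediate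
16 | 2-(trimethylsilyl)ethyl (4S)-2-(2-bromoprop-2-en-1-yl)-2-ethenyl-6,6-dimethyl-8-oxo-4-(triethylsilyloxy)octanoate, both epimers at the quaternary carbon | C=CC(CC(Br)=C)(C(=O)OCC[Si](C)(C)C)C[C@@H](O[Si](CC)(CC)CC)CC(C)(C)CC=O | intermediate
17 | 2-(trimethylsilyl)ethyl (4S,8S)-1-ethenyl-4-hydroxy-6,6-dimethyl-3-methylidene-8-(triethylsilyloxy)cyclononane-1-carboxylate, both epimers at the ester-bearing ring carbon | C=C1CC(C=C)(C(=O)OCC[Si](C)(C)C)C[C@@H](O[Si](CC)(CC)CC)CC(C)(C)C[C@@H]1O | intermediate
18 | 2-(trimethylsilyl)ethyl (4S,8S)-4-[tert-butyl(dimethyl)silyl]oxy-1-ethenyl-6,6-dimethyl-3-methylidene-8-(triethylsilyloxy)cyclononane-1-carboxylate, both epimers at the ester-bearing ring carbon | C=C1CC(C=C)(C(=O)OCC[Si](C)(C)C)C[C@@H](O[Si](CC)(CC)CC)CC(C)(C)C[C@@H]1O[Si](C)(C)C(C)(C)C | intermediate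
19 | 2-(trimethylsilyl)ethyl (1E,6S,10S)-6-[tert-butyl(dimethyl)silyl]oxy-8,8-dimethyl-5-methylidene-10-(triethylsilyloxy)cycloundec-1-ene-1-carboxylate | C=C1CC/C=C(/C(=O)OCC[Si](C)(C)C)C[C@@H](O[Si](CC)(CC)CC)CC(C)(C)C[C@@H]1O[Si](C)(C)C(C)(C)C | intermediate
20 | 2-(trimethylsilyl)ethyl (1E,6S,10S)-6-[tert-butyl(dimethyl)silyl]oxy-10-hydroxy-8,8-dimethyl-5-methylidenecycloundec-1-ene-1-carboxylate | C=C1CC/C=C(/C(=O)OCC[Si](C)(C)C)C[C@@H](O)CC(C)(C)C[C@@H]1O[Si](C)(C)C(C)(C)C | intermediate
21 | 2-(trimethylsilyl)ethyl (1E,6S,10S)-6-[tert-butyl(dimethyl)silyl]oxy-8,8-dimethyl-5-methylidene-10-{[(2Z)-2-methylbut-2-enoyl]oxy}cycloundec-1-ene-1-carboxylate | C=C1CC/C=C(/C(=O)OCC[Si](C)(C)C)C[C@@H](OC(=O)/C(C)=C\C)CC(C)(C)C[C@@H]1O[Si](C)(C)C(C)(C)C | intermediate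
22 | (1E,6S,10S)-6-hydroxy-8,8-dimethyl-5-methylidene-10-{[(2Z)-2-methylbut-2-enoyl]oxy}cycloundec-1-ene-1-carboxylic acid | C=C1CC/C=C(/C(=O)O)C[C@@H](OC(=O)/C(C)=C\C)CC(C)(C)C[C@@H]1O | target

Total step count: 14. Longest linear sequence: 13 steps (4 to 22, steps 2–14).

Steps most likely to fail

1. Step 11 (key step). The rearrangement may pass in part through the rotamer with the ester on the inside and give the enoate as a mixture of geometries. It may also be slow if the ring conformers hold the two termini apart, and ene-type decomposition could then compete at the temperature needed. Fallback: it sets out from 18 and comes back at 19. The rearrangement is run without relying on kinetic control of the geometry, and the resulting mixture, which contains the (1Z) isomer of 19 F1, is equilibrated with catalytic diphenyl disulfide under irradiation (benzene, 350 nm). Reversible thiyl radical addition to the enoate should funnel F1 to the more stable tiglate-type (1E) geometry of 19. No angelate is present at this stage that could be isomerised with it.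

2. Step 9. Nine-membered closure may be slow relative to protodebromination and intermolecular coupling, and the conformation of the closing ring rather than the ligand may decide which aldehyde face is attacked, which would erode the C6 configuration. Fallback: it sets out from 16 and comes back at 17. The closure is run with achiral CrCl2/NiCl2 (DMSO, high dilution) to give 17 together with the C6-epimeric alcohol F2. The mixture is oxidised with Dess–Martin periodinane to the cross-conjugated enone F3. Corey–Bakshi–Shibata reduction with the (R)-oxazaborolidine and catecholborane (alkenyl as the large group) should then return 17 with reagent control.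

3. Step 6. The β-silyloxy triflate may undergo elimination or decompose before C–C bond formation, and proton exchange between 13 and the dienolate may lead to double alkylation. Fallback: it sets out from 9 and comes back at 13. Mitsunobu cyclodehydration of 9 (PPh3, DIAD) gives the terminal epoxide F4 with retention at the secondary carbon. Dienolate 12 opens it at the primary carbon in the presence of BF3·OEt2 at −78 °C to the γ-hydroxy ester F5. F5 is silylated at once (TESOTf, 2,6-lutidine) to 13 before it can lactonise.

Further compounds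
F1 | step 11 | 2-(trimethylsilyl)ethyl (1Z,6S,10S)-6-[tert-butyl(dimethyl)silyl]oxy-8,8-dimethyl-5-methylidene-10-(triethylsilyloxy)cycloundec-1-ene-1-carboxylate | C=C1CC/C=C(\C(=O)OCC[Si](C)(C)C)C[C@@H](O[Si](CC)(CC)CC)CC(C)(C)C[C@@H]1O[Si](C)(C)C(C)(C)C
F2 | step 9 | 2-(trimethylsilyl)ethyl (4R,8S)-1-ethenyl-4-hydroxy-6,6-dimethyl-3-methylidene-8-(triethylsilyloxy)cyclononane-1-carboxylate, both epimers at the ester-bearing ring carbon | C=C1CC(C=C)(C(=O)OCC[Si](C)(C)C)C[C@@H](O[Si](CC)(CC)CC)CC(C)(C)C[C@H]1O
F3 | step 9 | 2-(trimethylsilyl)ethyl (8S)-1-ethenyl-6,6-dimethyl-3-methylidene-4-oxo-8-(triethylsilyloxy)cyclononane-1-carboxylate, both epimers at the ester-bearing ring carbon | C=C1CC(C=C)(C(=O)OCC[Si](C)(C)C)C[C@@H](O[Si](CC)(CC)CC)CC(C)(C)CC1=O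
F4 | step 6 | N-methoxy-N,3,3-trimethyl-4-[(2S)-oxiran-2-yl]butanamide | C1[C@@H](O1)CC(C)(C)CC(=O)N(C)OC
F5 | step 6 | 2-(trimethylsilyl)ethyl (4R)-2-ethenyl-4-hydroxy-8-[methoxy(methyl)amino]-6,6-dimethyl-8-oxooctanoate, both epimers at the ester α-carbon | C=CC(C(=O)OCC[Si](C)(C)C)C[C@@H](O)CC(C)(C)CC(=O)N(C)OC
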